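Product in the alpha run climbed to 90.7% by 120 s, while the substrate fell to 9.2%. I wanted to know what teal and green would do with other settings.

| setting | alpha | teal | green |
|---|---|---|---|
| substrate | 0.092 M | 0.092 M | 0.092 M |
| coupling partner | 0.25 M | 0.166 M | 0.166 M |
| scavenger | 0.138 M | 0.280 M | 0.140 M |
| free catalyst | 0.92 mM | 0.92 mM | 0.92 mM |
| impurity | 0.31 mM | 0.31 mM | 0.31 mM |
| remark | run made earlier |  |  |
| time |  | 3.0 min | 3.0 min |

- alpha (time / s: substrate / %, product / %): 20.0: 72.7, 25.9; 40.0: 52.8, 45.3; 60.0: 36.9, 62.1; 80.0: 24.9, 73.7; 120: 9.2, 90.7

(scatter of a reading: 0.5 percentage points)

- what was read earlier has a scatter of 0.5 percentage points, one standard deviation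
- no earlier run changes the charge of scavenger; that part of a forecast is a guess

* part of the substrate that has reacted at the end, teal
* part of the substrate that has reacted at the end, green
* what raising the concentration of scavenger from its lowest to its highest value here does to the part of the substrate that has reacted (changes below 5 percentage points count as none) (it falls / no change / it rises)

I took the settings one at a time, by hand. The time asked is longer than alpha's last reading, so I expected more product from that. The coupling partner is charged lower than in alpha, though still at 1.80 times the substrate's charge, so I expected a slower run if it enters the rate. Teal holds twice green's scavenger, but no earlier run varied it, so anything I said about it was a guess.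

Free catalyst and impurity stood at the same charges in alpha, teal and green, and I reckoned with those. I supposed that impurity removes free catalyst one for one. Free catalyst also leaves for its working round, but alpha made about 90.7 product per catalyst charged, so I took it that catalyst returns from that round and can meet the impurity again. I divided the rate at which spent catalyst forms by the rate at which impurity is lost: in the poisoning step that ratio is one at each moment, so time drops out, and spent catalyst made equals impurity consumed. If the impurity were used up, the spent part of the catalyst charge would come to 33.7%, impurity charge over catalyst charge: the poisoned share. In that side reaction the impurity would be the limiting reagent. I committed to that share for teal and green alike, and to no conversion figure of my own.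

The forecast gave 91% for teal, 91% for green and no change for the scavenger, saying: “Its kinetic role is untested, so I guess no change, with wide ranges”

Teal gave 96.8% and green 96.8%, higher than the forecast, and the scavenger moved the answer by 0.077 percentage points: no change.

    coupling partner + free catalyst → catalyst intermediate A (k = 29.0 L mol⁻¹ s⁻¹)
    substrate + catalyst intermediate A → catalyst intermediate B (k = 58.0 L mol⁻¹ s⁻¹)
    catalyst intermediate B ⇌ released group + catalyst intermediate C (K = 4.30 M, k = 11.0 s⁻¹)
    catalyst intermediate C → catalyst intermediate D (k = 18.0 s⁻¹)
    catalyst intermediate D ⇌ free catalyst + product (K = 0.140 M, k = 130 s⁻¹)
    substrate + released group ⇌ idle adduct, settled at all times (K = 7.50 L mol⁻¹)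
    scavenger + released group → scavenged by-product (k = 2.50 L mol⁻¹ s⁻¹)
    free catalyst + impurity → spent catalyst (k = 7300 L mol⁻¹ s⁻¹)

At 3.00 min teal held 33.7% of its catalyst as spent catalyst and 0% of its impurity, against my poisoned share of 33.7%. A neighbour of teal was charged with 0.230 mM of free catalyst, less than the impurity. The same division gave 135%, so 25.8% of the impurity should have stayed unused. That flask held 100% spent catalyst and 25.8% of its impurity, and 0.968% of its substrate had reacted.

Readings and results are calculated with made-up constants; scatter was added.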